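## Analysis of the target

The target 26 is made of two 2,3-diaryl-2,3-dihydrobenzofurans joined by the C3–C5' bond. The first unit is numbered O1, C2, C3, C3a, C4–C7, C7a (benzo ring A) and the second carries primes (benzo ring B). Ring A bears the (E)-4-hydroxystyryl group at C4 and OH at C6. C2 and C2' each carry a 4-hydroxyphenyl ring, C3' carries the 3,5-dihydroxyphenyl ring, and ring B has a free OH at C7' next to the ring oxygen O1'.

There are four stereocentres, (2S,3S) and (2'R,3'R), and both rings are trans. The two pairs lie on opposite sides of ring B, too far apart for one to direct the other, so each pair needs its own absolute control.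

The sensitive elements are:
- seven phenols;
- an electron-rich stilbene, which under acid can undergo Friedel–Crafts closure onto C4' or C6';
- the benzylic C2–O1 and C2'–O1' bonds, which ionise under acid (trans is the thermodynamic isomer);
- the doubly benzylic C3–H and C3'–H, whose removal would open the rings.

The hard part is ring B. It is a 1,2-dioxygenated arene with a further substituent at C5', and it must be made in the presence of other electron-rich arenes, which makes oxidative or electrophilic ring closures unselective.

The strategy rests on one feature: O1' (on C7a') and the C7'–OH sit on adjacent carbons of ring B. These are exactly the two atoms of an aryne across C7'–C7a', so a tethered alkoxide can add at C7a' and the carbanion left at C7' can be turned into the hydroxyl.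

## Retrosynthetic reasoning

**26 to 25.** The seven phenols are carried as methyl ethers to the end, because only methyl ethers survive lithium amides, aryllithiums, palladium catalysis and dilute acid alike. The last step is a global O-demethylation of 25.

**25 to 23 and 24.** The C4–vinyl bond is cut. The stilbene is the most acid- and oxidant-sensitive part, so it is attached last. The (E)-alkenylboronate 24 brings the geometry, and the bromide 23 carries the handle from the ring-A building block.

**23 to 17 and 20.** The first dihydrofuran is opened at C2–C3 and C2–O1, a [4+1] disconnection. C3 then becomes the exocyclic carbon of ortho-quinone methide 21 (released from sulfone 17), and C2 becomes the ylide carbon of 22 (from sulfonium salt 20). Because the stereocentres of ring B's unit are remote, the forward step must set (2S,3S) by reagent control, through the chiral sulfide in 20.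

**17 to 16 to 12 and 14.** The C3–C3a bond is cut between ring A and the benzylic carbon. The aldehyde carbon of 12 becomes C3, and ring A arrives as aryllithium 15, made from 14 by metalation between bromine and the acetal-type ether. The forward sequence must place the metal at that one position and then exchange the carbinol OH for a leaving group that a phenoxide can expel.

**12 to 10.** Functional-group changes only: the C7' phenol is capped as its methyl ether and the acetal is opened to the aldehyde.

**10 to 6 (key disconnection).** O1'–C7a' and C7'–O are cut together. Both bonds trace back to one C–F bond in 6: a C7'–C7a' aryne accepts the side-chain alkoxide at C7a' and leaves a carbanion at C7' that is converted to OH. Cutting here avoids any oxidative closure on a molecule with three electron-rich arenes and leaves C2' and C3' untouched. In 6 the fluorine sits on the carbon that becomes C7a', so that only one hydrogen is ortho to fluorine and only one aryne can form.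

**6 to 5 to 2, 3 and 4.** The C3'–aryl bond and the C2'–O bond (via C2'–B) are cut across the alkene of stilbene 3. One syn arylboration with bromide 2 and diboron 4 brings all three aryl groups of the second unit and both stereocentres. Syn addition to the E-alkene gives exactly the diastereomer that closes to the trans ring. The forward reaction must put boron on the carbon bearing the 4-methoxyphenyl ring and choose one alkene face.

**Building blocks.** 2 comes from aldehyde 1 by acetalisation, 14 from phenol 13 by etherification, and 20 from sulfide 18 and bromide 19.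

## Alternatives that were turned down

**Alternative 1:** Ring A and the first dihydrofuran are formed together by a (2+2+2) cyclotrimerisation. Diyne A2 (an ynol ether on O1/C2 and a propargylic alkyne on C3) is combined with alkynylboronate A3 under a cationic rhodium–bisphosphine catalyst (monovalent rhodium) to give A1.
- For: the substitution pattern of ring A (carbon substituent at C4, boron at C6 as the future OH) arises without any regiochemical question on a preformed arene. On that point it is stronger than the chosen route, whose step 7 depends on site-selective metalation.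
- Against: A2 already contains the complete second dihydrobenzofuran, so the real difficulty, the oxygenation of ring B, is not addressed.
- Against: A2 needs a secondary benzylic ynol ether next to a propargylic, doubly activated C3–H that can isomerise to an allene and racemise.
- Against: the orientation of A3 in the insertion (boron at C6 or C5) is not fixed by the tether.
- Against: after the key step, C4 still has to be oxidised and olefinated and C6 oxidised.
- Comparison: the chosen strategy solves ring B in one operation from a three-step precursor and uses only aromatic building blocks.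

**Alternative 2:** C2–aryl and C3–C5' are formed in one step by a conjunctive coupling. Alkenylboronate A5 and aryllithium A7 form a boron ate complex, which a palladium catalyst with a chiral ferrocenyl bisphosphine couples with bromide A6 through a 1,2-metallate shift, giving A4.
- For: both stereocentres of the first unit are set in one catalytic step, and the regiochemistry is dictated by where boron sits. On this point it is stronger than the chiral-ylide annulation of step 10.
- Against: A6 is the whole second unit with bromine at C5', so ring B again has to come from elsewhere.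
- Against: A5 is a β-aryl alkenylboronate with two ortho substituents, where direct transmetalation competes with the metallate shift.
- Against: the later ring closure must invert a 4-methoxybenzylic carbinol, where ionisation competes.
- Against: the aryl chloride has to survive the palladium step.
- Comparison: the chosen strategy delivers what A6 would require (aldehyde 12 is its formyl analogue) and keeps the risk in one well-defined aryne step.

**Alternative 3:** C2'–C3' of the second unit is formed by carbene C–H insertion. Diazoester A9, under a chiral dirhodium tetracarboxylate (divalent rhodium), inserts into the benzylic C–H of its own 4-methoxybenzyl ether, and base equilibration gives trans ester A8.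
- For: the oxygen pattern of ring B is bought with a vanillin-type arene, so there is no aryne and no site-selectivity question. On this point it is stronger than the chosen route. The insertion is also a well-established, catalyst-controlled reaction class.
- Against: C3' carries a methyl ester where the target has the 3,5-dihydroxyphenyl ring. Turning an ester carbon into an aryl substituent at a stereocentre needs a decarboxylative arylation or a de novo arene synthesis, several steps with a radical or enolisable centre at C3'.
- Comparison: the chosen route brings that aryl group in with stilbene 3 and sets C2' and C3' together, at the price of the aryne step.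

Key step: step 4

**Assumptions and remarks on the chemistry**
- Fluorine is placed ortho to the side chain in 6, on the carbon that becomes C7a', and not meta to it. A meta-fluorine would leave two hydrogens ortho to fluorine, and the one flanked by fluorine and the acetal would be metalated first, giving an aryne that the alkoxide cannot reach.
- The enantiomer of the NHC precursor in step 2 is chosen to deliver boron and aryl to the Re,Re face of 3, and that of sulfide 18 is chosen to give the (2S,3S) ring in step 10. Neither sense of induction is assigned in advance.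
- Both antipodes of sulfide 18 are taken as purchasable (otherwise one step from limonene).

## Route

Step 1
Reactants: 1 3-bromo-4-fluorobenzaldehyde
Product: 2 2-bromo-4-(dimethoxymethyl)-1-fluorobenzene
Conditions: HC(OMe)3, MeOH, p-TsOH·H2O (cat.), 22 °C
Reagents that add atoms: trimethyl orthoformate, COC(OC)OC
Why: Acid-catalysed acetalisation; the aldehyde must be masked because copper boryl species and aryllithiums add to C=O, and the C–F and C–Br bonds are untouched.

Step 2
Reactants: 2 2-bromo-4-(dimethoxymethyl)-1-fluorobenzene; 3 (E)-3,5,4'-trimethoxystilbene; 4 bis(pinacolato)diboron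
Product: 5 2-[(1R,2R)-2-[5-(dimethoxymethyl)-2-fluorophenyl]-2-(3,5-dimethoxyphenyl)-1-(4-methoxyphenyl)ethyl]-4,4,5,5-tetramethyl-1,3,2-dioxaborolane
Conditions: CuCl (5 mol%), trans-1,3-bis(2-methylphenyl)-4,5-diphenylimidazolinium tetrafluoroborate (6 mol%, using the enantiomer that gives the (1R,2R) product), Pd(OAc)2 (2 mol%), RuPhos (4 mol%), NaOtBu, toluene–THF, 22 °C
Reagents that add atoms: none
Why: Copper/palladium cooperative arylboration of a 1,2-disubstituted alkenylarene: the chiral NHC–copper boryl adds syn with boron on the carbon bearing the 4-methoxyphenyl ring (copper prefers the benzylic carbon next to the less electron-rich 3,5-dimethoxyphenyl ring), and the benzylcopper transmetalates with retention to the arylpalladium bromide formed from 2 before reductive elimination; the ligand on copper selects the Re,Re face, so both stereocentres (1R,2R) are set here.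

Step 3
Reactants: 5 the pinacol boronate
Product: 6 (1R,2R)-2-[5-(dimethoxymethyl)-2-fluorophenyl]-2-(3,5-dimethoxyphenyl)-1-(4-methoxyphenyl)ethan-1-ol
Conditions: NaBO3·4H2O, THF–H2O, 22 °C
Reagents that add atoms: sodium perborate tetrahydrate, [Na+].[O-]OB=O.O.O.O.O
Why: Oxidation of the secondary C–B bond by 1,2-shift of carbon from boron to oxygen with retention; the mild basic perborate does not ionise the 4-methoxybenzylic alcohol.

Step 4
Reactants: 6 the (1R,2R)-fluoro alcohol
Product: 10 (2R,3R)-5-(dimethoxymethyl)-3-(3,5-dimethoxyphenyl)-2-(4-methoxyphenyl)-2,3-dihydro-1-benzofuran-7-ol, via aryne lithium alkoxide 7 (not isolated), via 7-lithio dihydrobenzofuran 8 (not isolated), via dimethyl arylboronate 9 (not isolated)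
Conditions: LiTMP (lithium 2,2,6,6-tetramethylpiperidide, 3.0 equiv), THF, −78 → −30 °C; B(OMe)3, −78 → 0 °C; then NaOH, H2O2, H2O, 0 → 22 °C
Reagents that add atoms: lithium 2,2,6,6-tetramethylpiperidide, [Li]N1C(C)(C)CCCC1(C)C (lithium of 7 and 8); trimethyl borate, COB(OC)OC (boron of 9); hydrogen peroxide, OO (oxygen at C7')
Why: LiTMP first forms the lithium alkoxide and then removes the ring hydrogen next to the C–F carbon, the only hydrogen ortho to fluorine and so the most acidic one, so that loss of LiF on warming can give only the aryne 7 spanning the future C7a'–C7' pair. The alkoxide oxygen, tethered through C3' and C2' to the neighbouring ring carbon, adds to the proximal aryne carbon in the ring plane; this 5-exo-dig closure forms O1'–C7a' and the dihydrofuran ring, and attack at the distal aryne carbon is geometrically impossible. The negative charge is thereby left on C7', ortho to the new ring oxygen, as aryllithium 8, which B(OMe)3 converts to 9 and alkaline H2O2 oxidises with aryl migration from boron to oxygen, so the C7'–OH appears where the lithium was. The closest known reaction type is the aryne cyclisation of haloarenes that carry a tethered oxygen or nitrogen nucleophile under lithium amide conditions, with electrophilic trapping of the resulting ortho-heteroatom aryllithium (7-substituted benzoxazoles, indolines and dihydrobenzofurans). No stereocentre is created; C2' and C3' keep the configuration from step 2 because no bond to either is made or broken, and the trans ring follows from the syn relation of aryl and oxygen in 6. The step needs site selectivity of metalation (secured by the single ortho-fluoro hydrogen and by an amide base that responds to acidity and not to coordination by acetal or methoxy groups), regioselectivity of addition (secured by the tether), and chemoselectivity against amination of the aryne (the piperidide is too hindered) and against removal of the tertiary benzylic H–C3' beside the alkoxide (kinetically slow below −30 °C).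

Step 5
Reactants: 10 the 7-hydroxy dihydrobenzofuran acetal
Product: 12 (2R,3R)-3-(3,5-dimethoxyphenyl)-7-methoxy-2-(4-methoxyphenyl)-2,3-dihydro-1-benzofuran-5-carbaldehyde, via methyl ether acetal 11 (not isolated)
Conditions: MeI, K2CO3, DMF, 22 °C; then 1 M HCl, THF, 22 °C
Reagents that add atoms: iodomethane, CI
Why: Williamson methylation of the only free phenol, then hydrolysis of the dimethyl acetal of an electron-rich benzaldehyde under dilute acid that leaves the C2'–O1' bond intact.

Step 6
Reactants: 13 3-bromo-5-methoxyphenol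
Product: 14 1-bromo-3-methoxy-5-(methoxymethoxy)benzene
Conditions: MOMCl, iPr2NEt, CH2Cl2, 0 → 22 °C
Reagents that add atoms: chloromethyl methyl ether, COCCl
Why: O-Alkylation of the phenol; the methoxymethyl ether is the ortho-directing, acid-removable group needed in steps 7 and 8.

Step 7
Reactants: 14 1-bromo-3-methoxy-5-(methoxymethoxy)benzene; 12 the aldehyde
Product: 16 [2-bromo-4-methoxy-6-(methoxymethoxy)phenyl][(2R,3R)-3-(3,5-dimethoxyphenyl)-7-methoxy-2-(4-methoxyphenyl)-2,3-dihydro-1-benzofuran-5-yl]methanol (both carbinol epimers), via 2-lithio aryl ether 15 (not isolated)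
Conditions: LiN(iPr)2 (lithium diisopropylamide, 1.2 equiv), 14 (1.3 equiv), THF, −78 °C; 12, −78 °C; AcOH quench at −78 °C
Reagents that add atoms: lithium diisopropylamide, [Li]N(C(C)C)C(C)C (lithium of 15)
Why: Directed ortho-metalation by a lithium amide (no bromine–lithium exchange) at the C–H flanked by bromine and the chelating OMOM group, then 1,2-addition to the non-enolisable aldehyde at −78 °C before the ortho-bromoaryllithium can lose LiBr; the new carbinol centre is destroyed in step 10, so its configuration is irrelevant.

Step 8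
Reactants: 16 the diaryl carbinol
Product: 17 3-bromo-2-{[(2R,3R)-3-(3,5-dimethoxyphenyl)-7-methoxy-2-(4-methoxyphenyl)-2,3-dihydro-1-benzofuran-5-yl](4-methylbenzenesulfonyl)methyl}-5-methoxyphenol (both epimers at the sulfonyl carbon)
Conditions: p-TolSO2Na (sodium p-toluenesulfinate, 3 equiv), HCl, MeOH–THF, 40 °C
Reagents that add atoms: sodium p-toluenesulfinate, Cc1ccc(cc1)S(=O)[O-].[Na+]
Why: Acid removes the MOM ether and ionises the doubly activated benzhydrol; the sulfinate captures the cation at sulfur (SN1) to give a 2-(tosylalkyl)phenol, the standard base-triggered precursor of an ortho-quinone methide.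

Step 9
Reactants: 18 isothiocineole (the enantiomer that gives the (2S,3S) ring in step 10); 19 4-methoxybenzyl bromide
Product: 20 6-(4-methoxybenzyl)-4,7,7-trimethyl-6-thioniabicyclo[3.2.1]octane trifluoromethanesulfonate
Conditions: LiOTf, CH2Cl2–H2O, 22 °C
Reagents that add atoms: lithium trifluoromethanesulfonate, [Li+].[O-]S(=O)(=O)C(F)(F)F
Why: S-Alkylation of the sulfide by the benzylic bromide with exchange to the non-nucleophilic triflate; alkylation on the exposed sulfur lone pair should give one sulfonium diastereomer.

Step 10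
Reactants: 17 the sulfonyl phenol; 20 the chiral sulfonium triflate
Product: 23 (2R,3R)-5-[(2S,3S)-4-bromo-6-methoxy-2-(4-methoxyphenyl)-2,3-dihydro-1-benzofuran-3-yl]-3-(3,5-dimethoxyphenyl)-7-methoxy-2-(4-methoxyphenyl)-2,3-dihydro-1-benzofuran, via ortho-quinone methide 21 (not isolated), via sulfonium ylide 22 (not isolated)
Conditions: Cs2CO3 (3 equiv), MeCN–CH2Cl2, −20 → 22 °C
Reagents that add atoms: none
Why: Proposed new method: base expels sulfinate from the phenoxide of 17 to give ortho-quinone methide 21 and deprotonates 20 to the benzylic ylide 22, which adds to the exocyclic carbon of 21 and is then displaced from C2 by the phenoxide in a 5-exo-tet SN2 step with inversion; the closest known reaction types are the [4+1] annulation of ortho-quinone methides from 2-(tosylalkyl)phenols with carbonyl-stabilised sulfonium ylides (trans-2,3-dihydrobenzofurans) and the asymmetric epoxidation and cyclopropanation with isothiocineole-derived benzylic ylides; the chosen sulfide enantiomer shields one face of the ylide so that the sulfonium-bearing carbon is formed R and becomes (2S) after inversion, and the anti approach of the two aryl groups gives the trans ring and hence (3S).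

Step 11
Reactants: 23 the bromide; 24 (E)-2-[2-(4-methoxyphenyl)ethenyl]-4,4,5,5-tetramethyl-1,3,2-dioxaborolane
Product: 25 (2R,3R)-3-(3,5-dimethoxyphenyl)-7-methoxy-5-[(2S,3S)-6-methoxy-2-(4-methoxyphenyl)-4-[(E)-2-(4-methoxyphenyl)ethenyl]-2,3-dihydro-1-benzofuran-3-yl]-2-(4-methoxyphenyl)-2,3-dihydro-1-benzofuran
Conditions: Pd(OAc)2 (5 mol%), SPhos (10 mol%), K3PO4, toluene–H2O, 90 °C
Reagents that add atoms: none
Why: Suzuki–Miyaura coupling; the bulky biarylphosphine allows oxidative addition of the ortho-substituted, electron-rich aryl bromide, and the alkenylboronate transfers with retention of the E geometry.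

Step 12
Reactants: 25 the heptamethyl ether
Product: 26 the target, (2R,3R)-3-(3,5-dihydroxyphenyl)-5-[(2S,3S)-6-hydroxy-2-(4-hydroxyphenyl)-4-[(E)-2-(4-hydroxyphenyl)ethenyl]-2,3-dihydro-1-benzofuran-3-yl]-2-(4-hydroxyphenyl)-2,3-dihydro-1-benzofuran-7-ol
Conditions: BBr3 (excess), CH2Cl2, −78 → 0 °C; MeOH–H2O quench
Reagents that add atoms: none
Why: Lewis-acid cleavage of all seven aryl methyl ethers (boron coordinates oxygen, bromide attacks methyl by SN2) at low temperature; a dihydrofuran C–O bond that opens should reclose to the thermodynamically preferred trans ring.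

## Compound list

1 | 3-bromo-4-fluorobenzaldehyde | O=Cc1ccc(F)c(Br)c1 | starting material
2 | 2-bromo-4-(dimethoxymethyl)-1-fluorobenzene | COC(OC)c1ccc(F)c(Br)c1 | intermediate
3 | (E)-3,5,4'-trimethoxystilbene | COc1ccc(/C=C/c2cc(OC)cc(OC)c2)cc1 | starting material
4 | bis(pinacolato)diboron | CC1(C)OB(B2OC(C)(C)C(C)(C)O2)OC1(C)C | starting material
5 | 2-[(1R,2R)-2-[5-(dimethoxymethyl)-2-fluorophenyl]-2-(3,5-dimethoxyphenyl)-1-(4-methoxyphenyl)ethyl]-4,4,5,5-tetramethyl-1,3,2-dioxaborolane | COC(OC)c1ccc(F)c(c1)[C@@H](c1cc(OC)cc(OC)c1)[C@H](c1ccc(OC)cc1)B1OC(C)(C)C(C)(C)O1 | intermediate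
6 | (1R,2R)-2-[5-(dimethoxymethyl)-2-fluorophenyl]-2-(3,5-dimethoxyphenyl)-1-(4-methoxyphenyl)ethan-1-ol | COC(OC)c1ccc(F)c(c1)[C@@H](c1cc(OC)cc(OC)c1)[C@H](c1ccc(OC)cc1)O | intermediate
7 | lithium alkoxide of the aryne from 6 (triple bond between the former C–F carbon and its neighbour) | COC(OC)C1=CC#CC(=C1)[C@@H](c1cc(OC)cc(OC)c1)[C@H](c1ccc(OC)cc1)O[Li] | intermediate (not isolated)
8 | (2R,3R)-5-(dimethoxymethyl)-3-(3,5-dimethoxyphenyl)-2-(4-methoxyphenyl)-2,3-dihydro-1-benzofuran-7-yllithium | COC(OC)c1cc([Li])c2c(c1)[C@@H](c1cc(OC)cc(OC)c1)[C@H](c1ccc(OC)cc1)O2 | intermediate (not isolated)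
9 | dimethyl [(2R,3R)-5-(dimethoxymethyl)-3-(3,5-dimethoxyphenyl)-2-(4-methoxyphenyl)-2,3-dihydro-1-benzofuran-7-yl]boronate | COC(OC)c1cc(B(OC)OC)c2c(c1)[C@@H](c1cc(OC)cc(OC)c1)[C@H](c1ccc(OC)cc1)O2 | intermediate (not isolated)
10 | (2R,3R)-5-(dimethoxymethyl)-3-(3,5-dimethoxyphenyl)-2-(4-methoxyphenyl)-2,3-dihydro-1-benzofuran-7-ol | COC(OC)c1cc(O)c2c(c1)[C@@H](c1cc(OC)cc(OC)c1)[C@H](c1ccc(OC)cc1)O2 | intermediate
11 | (2R,3R)-5-(dimethoxymethyl)-3-(3,5-dimethoxyphenyl)-7-methoxy-2-(4-methoxyphenyl)-2,3-dihydro-1-benzofuran | COC(OC)c1cc(OC)c2c(c1)[C@@H](c1cc(OC)cc(OC)c1)[C@H](c1ccc(OC)cc1)O2 | intermediate (not isolated)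
12 | (2R,3R)-3-(3,5-dimethoxyphenyl)-7-methoxy-2-(4-methoxyphenyl)-2,3-dihydro-1-benzofuran-5-carbaldehyde | O=Cc1cc(OC)c2c(c1)[C@@H](c1cc(OC)cc(OC)c1)[C@H](c1ccc(OC)cc1)O2 | intermediate
13 | 3-bromo-5-methoxyphenol | COc1cc(O)cc(Br)c1 | starting material
14 | 1-bromo-3-methoxy-5-(methoxymethoxy)benzene | COCOc1cc(OC)cc(Br)c1 | intermediate
15 | [2-bromo-4-methoxy-6-(methoxymethoxy)phenyl]lithium | COCOc1cc(OC)cc(Br)c1[Li] | intermediate (not isolated)
16 | [2-bromo-4-methoxy-6-(methoxymethoxy)phenyl][(2R,3R)-3-(3,5-dimethoxyphenyl)-7-methoxy-2-(4-methoxyphenyl)-2,3-dihydro-1-benzofuran-5-yl]methanol, both carbinol epimers | OC(c1c(Br)cc(OC)cc1OCOC)c1cc(OC)c2c(c1)[C@@H](c1cc(OC)cc(OC)c1)[C@H](c1ccc(OC)cc1)O2 | intermediate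
17 | 3-bromo-2-{[(2R,3R)-3-(3,5-dimethoxyphenyl)-7-methoxy-2-(4-methoxyphenyl)-2,3-dihydro-1-benzofuran-5-yl](4-methylbenzenesulfonyl)methyl}-5-methoxyphenol, both epimers at the sulfonyl carbon | Cc1ccc(cc1)S(=O)(=O)C(c1c(Br)cc(OC)cc1O)c1cc(OC)c2c(c1)[C@@H](c1cc(OC)cc(OC)c1)[C@H](c1ccc(OC)cc1)O2 | intermediate
18 | isothiocineole, 4,7,7-trimethyl-6-thiabicyclo[3.2.1]octane (one enantiomer; the SMILES of 18, 20 and 22 omit its stereocentres) | CC1CCC2CC1SC2(C)C | starting material
19 | 4-methoxybenzyl bromide | COc1ccc(CBr)cc1 | starting material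
20 | 6-(4-methoxybenzyl)-4,7,7-trimethyl-6-thioniabicyclo[3.2.1]octane trifluoromethanesulfonate (sulfur configuration as formed on alkylation) | CC1CCC2CC1[S+](Cc1ccc(OC)cc1)C2(C)C.[O-]S(=O)(=O)C(F)(F)F | intermediate
21 | ortho-quinone methide: 5-bromo-6-{[(2R,3R)-3-(3,5-dimethoxyphenyl)-7-methoxy-2-(4-methoxyphenyl)-2,3-dihydro-1-benzofuran-5-yl]methylidene}-3-methoxycyclohexa-2,4-dien-1-one | O=C1C=C(OC)C=C(Br)C1=Cc1cc(OC)c2c(c1)[C@@H](c1cc(OC)cc(OC)c1)[C@H](c1ccc(OC)cc1)O2 | intermediate (not isolated)
22 | sulfonium ylide from 20 (4-methoxybenzylide) | CC1CCC2CC1[S+]([CH-]c1ccc(OC)cc1)C2(C)C | intermediate (not isolated)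
23 | (2R,3R)-5-[(2S,3S)-4-bromo-6-methoxy-2-(4-methoxyphenyl)-2,3-dihydro-1-benzofuran-3-yl]-3-(3,5-dimethoxyphenyl)-7-methoxy-2-(4-methoxyphenyl)-2,3-dihydro-1-benzofuran | Brc1cc(OC)cc2c1[C@H](c1cc(OC)c3c(c1)[C@@H](c1cc(OC)cc(OC)c1)[C@H](c1ccc(OC)cc1)O3)[C@@H](c1ccc(OC)cc1)O2 | intermediate
24 | (E)-2-[2-(4-methoxyphenyl)ethenyl]-4,4,5,5-tetramethyl-1,3,2-dioxaborolane | COc1ccc(/C=C/B2OC(C)(C)C(C)(C)O2)cc1 | starting material
25 | heptamethyl ether of the target | COc1ccc(/C=C/c2cc(OC)cc3c2[C@H](c2cc(OC)c4c(c2)[C@@H](c2cc(OC)cc(OC)c2)[C@H](c2ccc(OC)cc2)O4)[C@@H](c2ccc(OC)cc2)O3)cc1 | intermediate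
26 | CNP0172909.1, (2S,3S,2'R,3'R) | Oc1ccc(/C=C/c2cc(O)cc3c2[C@H](c2cc(O)c4c(c2)[C@@H](c2cc(O)cc(O)c2)[C@H](c2ccc(O)cc2)O4)[C@@H](c2ccc(O)cc2)O3)cc1 | target

## Step count and risk

Total: 12 steps. Longest linear sequence: 10 steps (1, 2, 3, 4, 5, 7, 8, 10, 11, 12); steps 6 and 9 make side components.

**Step 10 (Proposed new method).** The facial discrimination of the ylide may be insufficient, because the stereocentres of the second unit are too remote to help. The trans selectivity of the addition may erode, or the phenoxide may be O-benzylated by the sulfonium salt before sulfinate is lost.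

The fallback uses known chemistry, the enantioselective intramolecular C–H insertion of a donor/donor rhodium carbene. It sets out from 12 and 13 and returns at 23. Phenol 13 is converted with 4-methoxybenzyl chloride and K2CO3 into 1-bromo-3-methoxy-5-[(4-methoxyphenyl)methoxy]benzene F1. F1 is metalated as in step 7 and added to 12 to give the carbinol F2, which is oxidised (Dess–Martin periodinane) to the diaryl ketone F3. Hydrazine under forcing conditions gives the hydrazone F4. MnO2 oxidises F4 to the diaryldiazomethane F5, which the chiral catalyst dirhodium tetrakis[N-phthaloyl-adamantylglycinate], Rh2(PTAD)4 (divalent rhodium; the catalyst enantiomer is chosen to set the required (3S) centre), inserts into the benzylic C–H of the 4-methoxybenzyl ether to give the cis-(2R,3S)-dihydrobenzofuran F6. Brief exposure to BF3·OEt2 epimerises C2 through the 4-methoxybenzylic cation to the trans compound 23.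

**Step 4 (key step).** The C7' aryllithium may be protonated by the liberated amine before borylation, or the lithium may migrate to the position between the two methoxy groups of the resorcinol ring. Deprotonation at C3' may open the new ring by β-elimination of the phenoxide.

The fallback forms the same ring by attack of a phenol on a benzylic cation, with the ring-B oxygens bought in. It sets out from 3 and 4 and returns at 12. 5-Bromovanillin F7 is protected as 3-bromo-5-methoxy-4-(methoxymethoxy)benzaldehyde F8 and acetalised to 1-bromo-5-(dimethoxymethyl)-3-methoxy-2-(methoxymethoxy)benzene F9. Arylboration of 3 with F9 and 4 under the conditions of step 2 gives the boronate F10, and perborate oxidation gives the alcohol F11. HCl in MeOH–THF then removes the MOM group and the acetal and closes the dihydrofuran through the 4-methoxybenzylic cation (trans by thermodynamic control), giving 12.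

**Step 2.** Borylcupration may run the wrong way round, because the electronic difference between the two aryl groups of 3 is modest. The enantioselectivity of stilbene insertion may be low.

The fallback swaps the roles of the aryl groups so that a more polarised alkene is used. It sets out from 2 and returns at 5. Sonogashira coupling of 2 with 4-ethynylanisole (Pd(PPh3)2Cl2, CuI, Et3N) gives the diarylalkyne F12. Semi-hydrogenation over Pd/CaCO3 poisoned with Pb(OAc)2 gives the (Z)-stilbene F13. Syn arylboration of F13 with 1-bromo-3,5-dimethoxybenzene and 4 then places copper next to the electron-poor fluoroaryl ring and, from the Z-alkene, gives the same diastereomer 5.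

**Step 7.** Metalation may occur at the other bromine-flanked position (between bromine and methoxy), or the ortho-bromoaryllithium may lose LiBr to an aryne before it meets the aldehyde.

The fallback uses a stronger directing group. It sets out from 13 and 12 and returns at 17. Phenol 13 is converted with diethylcarbamoyl chloride into 3-bromo-5-methoxyphenyl N,N-diethylcarbamate F14. Metalation with LiN(iPr)2 at −78 °C and addition to 12 give the hydroxy carbamate F15. LiAlH4 removes the carbamate to give the phenol carbinol F16, which under the sulfinate and acid conditions of step 8 gives 17.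

**Step 12.** HBr formed during demethylation may drive Friedel–Crafts cyclisation of the stilbene onto ring B, or open the dihydrofurans irreversibly.

The fallback demethylates before the stilbene is present and finishes with a mild ester cleavage. It sets out from 23 and returns at 26. BBr3 converts 23 into the hexaphenol bromide F17. Ac2O and pyridine give the hexaacetate F18. A Heck reaction with 4-acetoxystyrene (Pd(OAc)2, P(o-tol)3, Et3N) gives the heptaacetate F19, and K2CO3 in MeOH releases 26.

## Further compounds

F1 | step 10 | 1-bromo-3-methoxy-5-[(4-methoxyphenyl)methoxy]benzene | COc1ccc(COc2cc(OC)cc(Br)c2)cc1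
F2 | step 10 | {2-bromo-4-methoxy-6-[(4-methoxyphenyl)methoxy]phenyl}[(2R,3R)-3-(3,5-dimethoxyphenyl)-7-methoxy-2-(4-methoxyphenyl)-2,3-dihydro-1-benzofuran-5-yl]methanol | OC(c1c(Br)cc(OC)cc1OCc1ccc(OC)cc1)c1cc(OC)c2c(c1)[C@@H](c1cc(OC)cc(OC)c1)[C@H](c1ccc(OC)cc1)O2
F3 | step 10 | {2-bromo-4-methoxy-6-[(4-methoxyphenyl)methoxy]phenyl}[(2R,3R)-3-(3,5-dimethoxyphenyl)-7-methoxy-2-(4-methoxyphenyl)-2,3-dihydro-1-benzofuran-5-yl]methanone | O=C(c1c(Br)cc(OC)cc1OCc1ccc(OC)cc1)c1cc(OC)c2c(c1)[C@@H](c1cc(OC)cc(OC)c1)[C@H](c1ccc(OC)cc1)O2
F4 | step 10 | hydrazone of F3 | NN=C(c1c(Br)cc(OC)cc1OCc1ccc(OC)cc1)c1cc(OC)c2c(c1)[C@@H](c1cc(OC)cc(OC)c1)[C@H](c1ccc(OC)cc1)O2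
F5 | step 10 | diaryldiazomethane from F4 | [N-]=[N+]=C(c1c(Br)cc(OC)cc1OCc1ccc(OC)cc1)c1cc(OC)c2c(c1)[C@@H](c1cc(OC)cc(OC)c1)[C@H](c1ccc(OC)cc1)O2
F6 | step 10 | (2R,3R)-5-[(2R,3S)-4-bromo-6-methoxy-2-(4-methoxyphenyl)-2,3-dihydro-1-benzofuran-3-yl]-3-(3,5-dimethoxyphenyl)-7-methoxy-2-(4-methoxyphenyl)-2,3-dihydro-1-benzofuran (cis in the first ring) | Brc1cc(OC)cc2c1[C@H](c1cc(OC)c3c(c1)[C@@H](c1cc(OC)cc(OC)c1)[C@H](c1ccc(OC)cc1)O3)[C@H](c1ccc(OC)cc1)O2
F7 | step 4 | 5-bromovanillin, 3-bromo-4-hydroxy-5-methoxybenzaldehyde | COc1cc(C=O)cc(Br)c1O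
F8 | step 4 | 3-bromo-5-methoxy-4-(methoxymethoxy)benzaldehyde | COCOc1c(Br)cc(C=O)cc1OC
F9 | step 4 | 1-bromo-5-(dimethoxymethyl)-3-methoxy-2-(methoxymethoxy)benzene | COCOc1c(Br)cc(C(OC)OC)cc1OC
F10 | step 4 | 2-[(1R,2R)-2-[5-(dimethoxymethyl)-3-methoxy-2-(methoxymethoxy)phenyl]-2-(3,5-dimethoxyphenyl)-1-(4-methoxyphenyl)ethyl]-4,4,5,5-tetramethyl-1,3,2-dioxaborolane | COCOc1c(OC)cc(C(OC)OC)cc1[C@@H](c1cc(OC)cc(OC)c1)[C@H](c1ccc(OC)cc1)B1OC(C)(C)C(C)(C)O1
F11 | step 4 | (1R,2R)-2-[5-(dimethoxymethyl)-3-methoxy-2-(methoxymethoxy)phenyl]-2-(3,5-dimethoxyphenyl)-1-(4-methoxyphenyl)ethan-1-ol | COCOc1c(OC)cc(C(OC)OC)cc1[C@@H](c1cc(OC)cc(OC)c1)[C@H](c1ccc(OC)cc1)O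
F12 | step 2 | 4-(dimethoxymethyl)-1-fluoro-2-[(4-methoxyphenyl)ethynyl]benzene | COC(OC)c1ccc(F)c(c1)C#Cc1ccc(OC)cc1
F13 | step 2 | 4-(dimethoxymethyl)-1-fluoro-2-[(Z)-2-(4-methoxyphenyl)ethenyl]benzene | COC(OC)c1ccc(F)c(c1)/C=C\c1ccc(OC)cc1
F14 | step 7 | 3-bromo-5-methoxyphenyl N,N-diethylcarbamate | CCN(CC)C(=O)Oc1cc(OC)cc(Br)c1
F15 | step 7 | 3-bromo-2-{[(2R,3R)-3-(3,5-dimethoxyphenyl)-7-methoxy-2-(4-methoxyphenyl)-2,3-dihydro-1-benzofuran-5-yl](hydroxy)methyl}-5-methoxyphenyl N,N-diethylcarbamate | CCN(CC)C(=O)Oc1cc(OC)cc(Br)c1C(O)c1cc(OC)c2c(c1)[C@@H](c1cc(OC)cc(OC)c1)[C@H](c1ccc(OC)cc1)O2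
F16 | step 7 | 3-bromo-2-{[(2R,3R)-3-(3,5-dimethoxyphenyl)-7-methoxy-2-(4-methoxyphenyl)-2,3-dihydro-1-benzofuran-5-yl](hydroxy)methyl}-5-methoxyphenol | Oc1cc(OC)cc(Br)c1C(O)c1cc(OC)c2c(c1)[C@@H](c1cc(OC)cc(OC)c1)[C@H](c1ccc(OC)cc1)O2
F17 | step 12 | hexaphenol corresponding to 23 (all six methyl ethers cleaved, bromine retained) | Brc1cc(O)cc2c1[C@H](c1cc(O)c3c(c1)[C@@H](c1cc(O)cc(O)c1)[C@H](c1ccc(O)cc1)O3)[C@@H](c1ccc(O)cc1)O2
F18 | step 12 | hexaacetate of F17 | Brc1cc(OC(C)=O)cc2c1[C@H](c1cc(OC(C)=O)c3c(c1)[C@@H](c1cc(OC(C)=O)cc(OC(C)=O)c1)[C@H](c1ccc(OC(C)=O)cc1)O3)[C@@H](c1ccc(OC(C)=O)cc1)O2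
F19 | step 12 | heptaacetate of 26 | CC(=O)Oc1ccc(/C=C/c2cc(OC(C)=O)cc3c2[C@H](c2cc(OC(C)=O)c4c(c2)[C@@H](c2cc(OC(C)=O)cc(OC(C)=O)c2)[C@H](c2ccc(OC(C)=O)cc2)O4)[C@@H](c2ccc(OC(C)=O)cc2)O3)cc1
A1 | alternative 1 | 6-boryl-4-(silyloxymethyl) first dihydrobenzofuran carrying the second unit at C3 | CC(C)(C)[Si](C)(C)OCc1cc(B2OC(C)(C)C(C)(C)O2)cc2c1[C@H](c5cc(OC)c6c(c5)[C@@H](c5cc(OC)cc(OC)c5)[C@H](c5ccc(OC)cc5)O6)[C@@H](c1ccc(OC)cc1)O2
A2 | alternative 1 | ynol-ether diyne precursor of A1 | CC(C)(C)[Si](C)(C)OCC#C[C@H](c1cc(OC)c2c(c1)[C@@H](c1cc(OC)cc(OC)c1)[C@H](c1ccc(OC)cc1)O2)[C@@H](c1ccc(OC)cc1)OC#C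
A3 | alternative 1 | ethynylboronic acid pinacol ester | C#CB1OC(C)(C)C(C)(C)O1
A4 | alternative 2 | acyclic 1,2,2-triarylethylboronate | Clc1cc(OC)cc(OCc2ccccc2)c1[C@H](c5cc(OC)c6c(c5)[C@@H](c5cc(OC)cc(OC)c5)[C@H](c5ccc(OC)cc5)O6)[C@H](c1ccc(OC)cc1)B1OC(C)(C)C(C)(C)O1
A5 | alternative 2 | (E)-2-[2-(benzyloxy)-6-chloro-4-methoxyphenyl]ethenylboronic acid pinacol ester | Clc1cc(OC)cc(OCc2ccccc2)c1/C=C/B1OC(C)(C)C(C)(C)O1
A6 | alternative 2 | (2R,3R)-5-bromo-3-(3,5-dimethoxyphenyl)-7-methoxy-2-(4-methoxyphenyl)-2,3-dihydro-1-benzofuran | Brc1cc(OC)c2c(c1)[C@@H](c1cc(OC)cc(OC)c1)[C@H](c1ccc(OC)cc1)O2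
A7 | alternative 2 | 4-methoxyphenyllithium | [Li]c1ccc(OC)cc1
A8 | alternative 3 | methyl trans-5-(1,3-dioxolan-2-yl)-7-methoxy-2-(4-methoxyphenyl)-2,3-dihydrobenzofuran-3-carboxylate | C1COC(O1)c1cc(OC)c2c(c1)[C@@H](C(=O)OC)[C@H](c1ccc(OC)cc1)O2
A9 | alternative 3 | methyl 2-diazo-2-{5-(1,3-dioxolan-2-yl)-3-methoxy-2-[(4-methoxyphenyl)methoxy]phenyl}acetate | COC(=O)C(=[N+]=[N-])c1cc(C2OCCO2)cc(OC)c1OCc1ccc(OC)cc1
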